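**Retrosynthetic overview**

1. The route rests on the cyclopentane edge C5–C6–C7–C8 with its C10 branch. The C7 secondary carbinol (β-OH) and the C8 tertiary carbinol (α-OH, β-C10H2O) are C3 and C4 of 2-deoxy-D-ribose, whose chain C1–C5 is C5–C6–C7–C8–C10, provided C8–H is replaced by C8–C9 with retention.
2. Endgame: C11H2OH from a C4 formyl group; the C10 coumarate and C1 (S)-3-methylpentanoate from the acids; the dihydropyran ring (C1–O2 bond) by lactolisation of a C1/C3/C11 trialdehyde made from a triol.
3. C5–C4 bond: Michael addition of malonate (C3, C4, C11) to the C5=C9 cyclopentene ester.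
4. Cyclopentane ring: C8–C9 bond by carbenoid insertion of a diazo keto ester into the dioxolane methine C8–H; the diazo keto ester comes from the protected sugar aldehyde and ethyl diazoacetate (C9, C1).
5. Ring order: cyclopentane first (step 7), dihydropyran second (step 12).

Key step: step 7

Assumption: iridoid numbering is used for all intermediates (C1, O2, C3, C4 with C11, C5–C9 ring fusion, C10 on C8); β is the face of H5 and H9. Lactol 16 is drawn as its 1β-hydroxy anomer although the anomers should equilibrate, and the enolisable C9 of 9 is drawn in one configuration.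

**Route**

Step 1
Reactants: 1 2-deoxy-D-ribose
Product: 2 2-deoxy-D-ribose propane-1,3-diyl dithioacetal
Conditions: HS(CH2)3SH, conc. HCl, 0 °C → rt
Reagents that add atoms: propane-1,3-dithiol SCCCS
Why: Acid-catalysed dithioacetal formation opens the pyranose and fixes the acyclic form without touching a stereocentre.

Step 2
Reactants: 2 dithioacetal triol
Product: 3 4,5-O-isopropylidene dithioacetal (3-OH free)
Conditions: 2,2-dimethoxypropane, p-TsOH·H2O (cat.), acetone, 0 °C → rt
Reagents that add atoms: 2,2-dimethoxypropane COC(C)(C)OC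
Why: Acetal exchange under thermodynamic control should favour the terminal 4,5-dioxolane over the cis-disubstituted 3,4-dioxolane and the 3,5-dioxane, leaving only the future O7 free.

Step 3
Reactants: 3 acetonide alcohol
Product: 4 3-O-TBS-4,5-O-isopropylidene dithioacetal
Conditions: TBSCl, imidazole, DMF, rt
Reagents that add atoms: tert-butyldimethylsilyl chloride CC(C)(C)[Si](C)(C)Cl
Why: Standard silylation of the single secondary hydroxyl; the bulky silyl group also lowers the nucleophilicity of O7 toward the later carbenoid.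

Step 4
Reactants: 4 silyl ether dithioacetal
Product: 5 3-O-TBS-4,5-O-isopropylidene-2-deoxy-aldehydo-D-ribose
Conditions: MeI, CaCO3, MeCN–H2O (4:1), 45 °C
Reagents that add atoms: water O
Why: S-Alkylative hydrolysis of the dithiane under CaCO3 buffering frees the aldehyde while acetonide and silyl ether survive, and the aldehyde has no α-stereocentre to lose.

Step 5
Reactants: 5 aldehyde; 6 ethyl diazoacetate
Product: 7 β-keto ester (ethyl 5-OTBS-5-(2,2-dimethyl-1,3-dioxolan-4-yl)-3-oxopentanoate, D-erythro as in 5)
Conditions: SnCl2 (10 mol%), CH2Cl2, rt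
Reagents that add atoms: none
Why: Roskamp reaction: SnCl2-promoted addition of the diazo carbon to the aldehyde and 1,2-hydride shift with loss of N2 give the β-keto ester under non-basic conditions, so the β-silyloxy group is not eliminated.

Step 6
Reactants: 7 β-keto ester
Product: 8 α-diazo β-keto ester
Conditions: 4-acetamidobenzenesulfonyl azide, Et3N, MeCN, 0 °C → rt
Reagents that add atoms: 4-acetamidobenzenesulfonyl azide CC(=O)Nc1ccc(cc1)S(=O)(=O)N=[N+]=[N-]
Why: Regitz diazo transfer to the active methylene between ketone and ester.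

Step 7
Reactants: 8 α-diazo β-keto ester
Product: 9 cyclopentanone β-keto ester (ring C5(=O)–C6H2–C7–C8–C9; 7β-OTBS; C8 spiro to the dioxolane with O8 α and C10 β; CO2Et on C9)
Conditions: Rh2(OAc)4 (1–2 mol%), CH2Cl2, slow addition, rt → reflux
Reagents that add atoms: none
Why: Rh2(OAc)4 (a dimer of divalent rhodium) expels N2 from 8 to give an electrophilic carbenoid at C9 flanked by ester and ketone, which inserts in a concerted three-centre transition state into the C8–H bond five atoms away. The closest known reaction type is the dirhodium-catalysed 1,5 C–H insertion of α-diazo β-keto esters to 2-oxocyclopentanecarboxylates, which is established for methine C–H bonds bearing an ether or acetal oxygen. The cyclopentanone (C5–C6–C7–C8–C9) closes by this 1,5-insertion through a chair-like six-membered array, forming the C8–C9 bond. C8 is set with retention because the C–C bond forms on the side of the departing hydrogen, so C4 of the sugar becomes the tertiary centre with O8 α and C10 β, while C9 is an enolisable centre of no consequence (erased in step 8) and C7 is untouched. The step needs insertion at C8–H in preference to 1,6-insertion at C10–H2, insertion into the ester ethyl group and oxonium ylide formation at O7 or O8. This should be secured by C8–H being the only tertiary, lone-pair-activated bond that gives a five-membered ring on the ketone side, by the bulky silyl group on O7 and the weakly donating acetal oxygen O8, and by the absence of an α-hydrogen for 1,2-shift.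

Step 8
Reactants: 9 cyclopentanone β-keto ester
Product: 10 enol triflate (C5–OTf, C5=C9, CO2Et on C9)
Conditions: Tf2O, i-Pr2NEt, CH2Cl2, −78 °C
Reagents that add atoms: trifluoromethanesulfonic anhydride FC(F)(F)S(=O)(=O)OS(=O)(=O)C(F)(F)F
Why: O-Sulfonylation of the enol of a cyclic β-keto ester; the amine base at low temperature avoids β-elimination of the C8 oxygen, and the labile C9 centre is erased here.

Step 9
Reactants: 10 enol triflate
Product: 11 cyclopentene ester (C5H=C9–CO2Et; 7β-OTBS; 8,10-acetonide)
Conditions: Pd(OAc)2 (5 mol%), PPh3, HCO2H, Et3N, DMF, 60 °C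
Reagents that add atoms: none
Why: Palladium-catalysed formate reduction of a vinyl triflate (oxidative addition to zerovalent palladium, formate-to-hydride exchange with loss of CO2, reductive elimination) replaces OTf by H and leaves the conjugated ester.

Step 10
Reactants: 11 cyclopentene ester; 12 diethyl malonate
Product: 13 triester (C5 carries CH(CO2Et)2 on the α face; H5 β; H9 β; CO2Et on C9 α)
Conditions: 12 (5 equiv), t-BuOK (0.3 equiv), THF–t-BuOH, 0 °C → rt; AcOH quench at 0 °C
Reagents that add atoms: none
Why: Michael addition of the malonate anion to C5 from the α face, anti to the C7 silyloxy group and the C10 methylene, should set C5 (H5 β), and protonation of the resulting ester enolate by malonate from the β face, anti to the new C5 substituent, should set C9 cis (H9 β) under conditions where the only base left is the weakly basic malonate anion, so C9 is not equilibrated.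

Step 11
Reactants: 13 triester
Product: 14 triol (C1H2OH on C9; C4 carries C3H2OH and C11H2OH)
Conditions: LiAlH4, THF, 0 °C → rt; Rochelle salt work-up
Reagents that add atoms: none
Why: LiAlH4 reduction of the three esters to primary alcohols; silyl ether and acetonide are inert, and C9 is configurationally fixed once it is no longer α to a carbonyl.

Step 12
Reactants: 14 triol
Product: 16 cis-fused 4-formyl lactol (1β-OH; C3=C4 enol ether; C11 formyl; 7β-OTBS; 8,10-acetonide), via trialdehyde 15 (not isolated)
Conditions: (COCl)2, DMSO, CH2Cl2, −78 °C; Et3N, −78 → 0 °C; aq. NH4Cl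
Reagents that add atoms: none
Why: Swern oxidation activates all three primary alcohols before base is added, so the trialdehyde should form at once without lactone formation; its malondialdehyde unit enolises and the enol OH adds to the cis-disposed C1 aldehyde (six-membered hemiacetal), with C1 set thermodynamically as the pseudo-axial 1β-OH on the convex face.

Step 13
Reactants: 16 lactol; 17 (S)-3-methylpentanoic acid
Product: 18 1β-O-[(S)-3-methylpentanoyl] 4-formyl iridoid (7β-OTBS; 8,10-acetonide)
Conditions: DCC, DMAP (cat.), CH2Cl2, 0 °C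
Reagents that add atoms: none
Why: Steglich esterification of the hemiacetal hydroxyl; the α face of C1 is shielded by the cyclopentane ring and the α-oxygen of the spiro-dioxolane on C8, so acylation of the equilibrating lactol should give the 1β ester, and the β-stereocentre of the acid cannot racemise.

Step 14
Reactants: 18 acetonide ester
Product: 19 8α,10-diol (C1 ester; C11 formyl; 7β-OTBS)
Conditions: AcOH–H2O (4:1), rt
Reagents that add atoms: none
Why: Mild acid hydrolysis of the acetonide; the secondary TBS ether should survive, and the C1 acyloxy acetal resists ionisation because the ring oxygen lone pair is tied up in the vinylogous formate.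

Step 15
Reactants: 20 p-coumaric acid
Product: 22 (E)-4-(tert-butyldimethylsilyloxy)cinnamic acid, via bis-silylated coumarate 21 (not isolated)
Conditions: TBSCl (2.5 equiv), imidazole, DMF, rt; then AcOH–THF–H2O, rt
Reagents that add atoms: tert-butyldimethylsilyl chloride CC(C)(C)[Si](C)(C)Cl
Why: Exhaustive silylation followed by selective hydrolysis of the labile silyl ester masks the phenol so that the acid cannot self-condense in the coupling.

Step 16
Reactants: 19 diol; 22 silyl-protected coumaric acid
Product: 23 10-O-(4-O-TBS-coumaroyl) derivative (8α-OH free; 7β-OTBS; C11 formyl; C1 ester)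
Conditions: DCC, DMAP (cat.), CH2Cl2, 0 °C
Reagents that add atoms: none
Why: Steglich esterification is selective for the primary C10 hydroxyl over the tertiary C8 hydroxyl, and the C7 hydroxyl is still silylated.

Step 17
Reactants: 23 bis-silyl ether
Product: 24 11-aldehyde with free 7β-OH, 8α-OH and phenol
Conditions: HF·pyridine, pyridine, THF, 0 °C → rt
Reagents that add atoms: none
Why: Buffered fluoride cleavage of the aryl and the secondary alkyl silyl ether, done while the enol ether is still deactivated as a vinylogous formate.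

Step 18
Reactants: 24 aldehyde
Product: 25 target (CNP0241834.1)
Conditions: NaBH4, CeCl3·7H2O, MeOH, −78 °C; pH 7 buffer
Reagents that add atoms: none
Why: Luche reduction: NaBH4 with CeCl3 should reduce the β-alkoxy enal 1,2 to the C11 allylic alcohol at low temperature faster than it touches the three esters.

**Compound list**

1 | 2-deoxy-D-ribose (open-chain form) | O=CC[C@H](O)[C@H](O)CO | starting material
2 | 2-deoxy-D-ribose propane-1,3-diyl dithioacetal, 2-[(2S,3R)-2,3,4-trihydroxybutyl]-1,3-dithiane | C1(C[C@H](O)[C@H](O)CO)SCCCS1 | intermediate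
3 | 4,5-O-isopropylidene dithioacetal, 3-OH free | C1(C[C@H](O)[C@H]2COC(C)(C)O2)SCCCS1 | intermediate
4 | 3-O-TBS-4,5-O-isopropylidene dithioacetal | C1(C[C@H](O[Si](C)(C)C(C)(C)C)[C@H]2COC(C)(C)O2)SCCCS1 | intermediate
5 | 3-O-TBS-4,5-O-isopropylidene-2-deoxy-aldehydo-D-ribose | O=CC[C@H](O[Si](C)(C)C(C)(C)C)[C@H]1COC(C)(C)O1 | intermediate
6 | ethyl diazoacetate | CCOC(=O)C=[N+]=[N-] | starting material
7 | β-keto ester, sugar configuration retained | CCOC(=O)CC(=O)C[C@H](O[Si](C)(C)C(C)(C)C)[C@H]1COC(C)(C)O1 | intermediate
8 | α-diazo β-keto ester | CCOC(=O)C(=[N+]=[N-])C(=O)C[C@H](O[Si](C)(C)C(C)(C)C)[C@H]1COC(C)(C)O1 | intermediate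
9 | cyclopentanone β-keto ester, 7β-OTBS, C8 spiro-dioxolane (O8 α, C10 β) | O=C1C[C@H](O[Si](C)(C)C(C)(C)C)[C@]2(COC(C)(C)O2)[C@H]1C(=O)OCC | intermediate
10 | enol triflate of 9 | C1[C@H](O[Si](C)(C)C(C)(C)C)[C@]2(COC(C)(C)O2)C(C(=O)OCC)=C1OS(=O)(=O)C(F)(F)F | intermediate
11 | C5=C9 cyclopentene ester | C1[C@H](O[Si](C)(C)C(C)(C)C)[C@]2(COC(C)(C)O2)C(C(=O)OCC)=C1 | intermediate
12 | diethyl malonate | CCOC(=O)CC(=O)OCC | starting material
13 | triester, H5 β, H9 β | C1[C@H](O[Si](C)(C)C(C)(C)C)[C@]2(COC(C)(C)O2)[C@@H](C(=O)OCC)[C@H]1C(C(=O)OCC)C(=O)OCC | intermediate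
14 | triol (C1, C3, C11 hydroxymethyls) | C1[C@H](O[Si](C)(C)C(C)(C)C)[C@]2(COC(C)(C)O2)[C@@H](CO)[C@H]1C(CO)CO | intermediate
15 | trialdehyde (not isolated) | C1[C@H](O[Si](C)(C)C(C)(C)C)[C@]2(COC(C)(C)O2)[C@@H](C=O)[C@H]1C(C=O)C=O | intermediate
16 | cis-fused 4-formyl lactol, 1β-OH | O[C@@H]1OC=C(C=O)[C@H]2C[C@H](O[Si](C)(C)C(C)(C)C)[C@]3(COC(C)(C)O3)[C@@H]12 | intermediate
17 | (S)-3-methylpentanoic acid | CC[C@H](C)CC(=O)O | starting material
18 | 1β-O-[(S)-3-methylpentanoyl] 4-formyl acetonide | CC[C@H](C)CC(=O)O[C@@H]1OC=C(C=O)[C@H]2C[C@H](O[Si](C)(C)C(C)(C)C)[C@]3(COC(C)(C)O3)[C@@H]12 | intermediate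
19 | 8α,10-diol | CC[C@H](C)CC(=O)O[C@@H]1OC=C(C=O)[C@H]2C[C@H](O[Si](C)(C)C(C)(C)C)[C@](O)(CO)[C@@H]12 | intermediate
20 | p-coumaric acid | OC(=O)/C=C/c1ccc(O)cc1 | starting material
21 | TBS (E)-4-(TBS-oxy)cinnamate (not isolated) | CC(C)(C)[Si](C)(C)OC(=O)/C=C/c1ccc(O[Si](C)(C)C(C)(C)C)cc1 | intermediate
22 | (E)-4-(tert-butyldimethylsilyloxy)cinnamic acid | OC(=O)/C=C/c1ccc(O[Si](C)(C)C(C)(C)C)cc1 | intermediate
23 | 10-O-(4-O-TBS-coumaroyl) 7-O-TBS 11-aldehyde | CC[C@H](C)CC(=O)O[C@@H]1OC=C(C=O)[C@H]2C[C@H](O[Si](C)(C)C(C)(C)C)[C@](O)(COC(=O)/C=C/c3ccc(O[Si](C)(C)C(C)(C)C)cc3)[C@@H]12 | intermediate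
24 | desilylated 11-aldehyde | CC[C@H](C)CC(=O)O[C@@H]1OC=C(C=O)[C@H]2C[C@H](O)[C@](O)(COC(=O)/C=C/c3ccc(O)cc3)[C@@H]12 | intermediate
25 | CNP0241834.1 | CC[C@H](C)CC(=O)O[C@@H]1OC=C(CO)[C@H]2C[C@H](O)[C@](O)(COC(=O)/C=C/c3ccc(O)cc3)[C@@H]12 | target

**Totals**

Total step count: 18. Longest linear sequence: 17 (steps 1–14 and 16–18; step 15 is the side branch).

**Three steps most likely to fail**

Step 10 (Michael addition). The addition to a trisubstituted cyclopentene ester may be slow and reversible, attack at C5 may show poor facial selectivity, and the C9 ester enolate may be protonated or later equilibrated to the 5,9-trans arrangement. Fallback, from 11 and back at 16: replace kinetic by thermodynamic control of C9. The addition is run under equilibrating conditions (NaOEt, EtOH, 50 °C) to give on purpose the 5,9-trans triester F1. LiAlH4 then gives the 9-epi triol F2, and Swern oxidation gives the 9-epi trialdehyde F3, whose trans-disposed C1 and C4 groups could close only a strained trans-fused lactol. Catalytic pyrrolidinium acetate in CH2Cl2 should then epimerise C9 through the enamine of the C1 aldehyde, which is less prone than an enolate to expel the C8 oxygen, and the cis isomer drains into the cis-fused lactol 16.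

Step 7 (key C–H insertion). The carbenoid may be diverted into oxonium ylide formation at the dioxolane or silyl ether oxygen or into 1,6-insertion at C10–H2, or it may insert slowly because the two β-oxygens deactivate the C8–H bond. Fallback, from 4 and back at 9: an open-chain precursor in which C8–H is α to a silyl ether and not to an acetal oxygen. Aqueous AcOH removes the acetonide of 4 to give the dithioacetal diol F4, and TESCl with imidazole gives the bis(triethylsilyl) ether F5. MeI with CaCO3 in aqueous MeCN frees the aldehyde F6, the Roskamp reaction with 6 (SnCl2) gives the β-keto ester F7, and diazo transfer gives the diazo keto ester F8. Rh2(OAc)4 should then give, by insertion with retention into the C8–H bond next to the silyloxy group, the cyclopentanone F9. HF·pyridine in THF–pyridine at 0 °C cleaves the two triethylsilyl ethers in preference to the secondary TBS ether to give the diol F10, and 2,2-dimethoxypropane with PPTS closes the acetonide to 9.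

Step 12 (triple oxidation and lactolisation). Partly oxidised intermediates may close to cyclic hemiacetals that are oxidised on to lactones, the half-oxidised 1,3-diol unit may eliminate to a 2-methylene aldehyde, and the C1 aldehyde may lose the C8 oxygen by β-elimination under the amine base. Fallback, from 11 and back at 16: bring C3 in at the aldehyde level so that no 1,3-diol is oxidised. The lithium enolate of ethyl 3,3-diethoxypropanoate (LiN(i-Pr)2, THF, −78 °C) is added to 11 and the ester enolate is quenched at −78 °C with 2,6-di-tert-butylphenol to give the diester acetal F11 (C4 epimers, C4 becomes sp2 later). LiAlH4 gives the diol acetal F12 and Swern oxidation gives the dialdehyde acetal F13. Dilute aqueous acid (AcOH–H2O–THF, 0 °C → rt) then hydrolyses the diethyl acetal, which is flanked by a formyl group and first loses ethanol to the β-ethoxy acrolein, and the liberated trialdehyde 15 closes to lactol 16.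

**Further compounds**

F1 | step 10 | 5,9-trans (9-epi) triester | C1[C@H](O[Si](C)(C)C(C)(C)C)[C@]2(COC(C)(C)O2)[C@H](C(=O)OCC)[C@H]1C(C(=O)OCC)C(=O)OCC
F2 | step 10 | 9-epi triol | C1[C@H](O[Si](C)(C)C(C)(C)C)[C@]2(COC(C)(C)O2)[C@H](CO)[C@H]1C(CO)CO
F3 | step 10 | 9-epi trialdehyde | C1[C@H](O[Si](C)(C)C(C)(C)C)[C@]2(COC(C)(C)O2)[C@H](C=O)[C@H]1C(C=O)C=O
F4 | step 7 | 3-O-TBS dithioacetal 4,5-diol | C1(C[C@H](O[Si](C)(C)C(C)(C)C)[C@H](O)CO)SCCCS1
F5 | step 7 | 3-O-TBS-4,5-bis-O-TES dithioacetal | C1(C[C@H](O[Si](C)(C)C(C)(C)C)[C@H](O[Si](CC)(CC)CC)CO[Si](CC)(CC)CC)SCCCS1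
F6 | step 7 | 3-O-TBS-4,5-bis-O-TES-2-deoxy-aldehydo-D-ribose | O=CC[C@H](O[Si](C)(C)C(C)(C)C)[C@H](O[Si](CC)(CC)CC)CO[Si](CC)(CC)CC
F7 | step 7 | open-chain tris-silyl β-keto ester | CCOC(=O)CC(=O)C[C@H](O[Si](C)(C)C(C)(C)C)[C@H](O[Si](CC)(CC)CC)CO[Si](CC)(CC)CC
F8 | step 7 | open-chain tris-silyl α-diazo β-keto ester | CCOC(=O)C(=[N+]=[N-])C(=O)C[C@H](O[Si](C)(C)C(C)(C)C)[C@H](O[Si](CC)(CC)CC)CO[Si](CC)(CC)CC
F9 | step 7 | cyclopentanone with 7β-OTBS, 8α-OTES and 10-OTES | O=C1C[C@H](O[Si](C)(C)C(C)(C)C)[C@](O[Si](CC)(CC)CC)(CO[Si](CC)(CC)CC)[C@H]1C(=O)OCC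
F10 | step 7 | cyclopentanone 8α,10-diol with 7β-OTBS | O=C1C[C@H](O[Si](C)(C)C(C)(C)C)[C@](O)(CO)[C@H]1C(=O)OCC
F11 | step 12 | diester diethyl acetal (C4 epimers) | C1[C@H](O[Si](C)(C)C(C)(C)C)[C@]2(COC(C)(C)O2)[C@@H](C(=O)OCC)[C@H]1C(C(=O)OCC)C(OCC)OCC
F12 | step 12 | diol diethyl acetal | C1[C@H](O[Si](C)(C)C(C)(C)C)[C@]2(COC(C)(C)O2)[C@@H](CO)[C@H]1C(CO)C(OCC)OCC
F13 | step 12 | dialdehyde diethyl acetal | C1[C@H](O[Si](C)(C)C(C)(C)C)[C@]2(COC(C)(C)O2)[C@@H](C=O)[C@H]1C(C=O)C(OCC)OCC
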